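Readings and results stem from a simulated flask with constants of no real substance; the scatter is artificial.

Saturday's flask is charged thinner than Sunday's, 0.067 M against 0.10 M, yet target levels off at about the same fraction of the charge in both.

| flask | substrate | remark | time |
|---|---|---|---|
| Sunday's | 0.10 M | the very flask that is asked about, followed so far |  |
| Saturday's | 0.067 M | run made earlier |  |
| flask | 0.10 M |  | 50 min |

- Sunday's (time / min: target / %, substrate / %): 1.50: 11.6, 0.3; 5.00: 12.3, 0.4; 8.00: 12.3, 0.8; 12.0: 11.6, 1.4; 20.0: 11.9, 0.4; 25.0: 11.0, 1.1; 30.0: 11.5, 1.0
- Saturday's (time / min: target / %, substrate / %): 0.250: 7.0, 0.9; 0.417: 9.1, 1.2; 0.667: 11.3, 0.7; 1.00: 11.9, 0.5; 1.50: 11.7, 1.0; 2.50: 12.7, 0.6; 4.00: 12.1, 0.6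

(standard deviation of a reading: 0.3 percentage points)

- alpha: at 50 min add substrate, 50.0% of the amount charged, then wait 1.5 h
- delta: change nothing and wait 1.5 h more
- theta: at 50 min take out 90% of the target then present, then wait 1.5 h

- target that was removed still counts
- additions bring no volume worth counting

* target, in percent of the substrate first charged, at 50 min
* which option adds most target ("none" when 2 percentage points or less is all one gets) (alpha / delta / theta / none)
* target present, with what was taken out counted in, in percent of the substrate first charged, after delta
* target present, with what was taken out counted in, in percent of the substrate first charged, after theta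

*What number do you carry?* Saturday's readings from 1.00 min on average 12.1%. I call this the pool share: the fraction of what remains in the flask that stands as target once it has relaxed, a rapid pre-equilibrium.

*How fast does it relax?* Saturday's first reading gives 3.46 /min, a half-life near 0.200 min.

*And the weak spot, Sunday's drift?* Readings up to 8.00 min average 12.1%, and those from 20.0 min on average 11.5%. That reads as a drain of 0.002529 /min, though the fall of 0.6 percentage points stands against a scatter of 0.24 points, a ratio of 2.45.

*Does the comparison drift?* Relaxation is 1368 times the drain. If both are first order, as equal shares at both charges suggest, that ratio stays put while the pool shrinks, so target follows pool share times pool.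

*Your commitment?* For Sunday's flask at 50 min, 10.7%. Removal beats waiting by about 9.6 points, and addition by about 6 points, so I take theta.

The forecast says 11.5%, above my figure, with theta best, 10.8% after delta and 20% after theta: “this looks like a first-order equilibrium”.

Sunday's flask gives 11.3%, and theta is best: theta adds 7.8 points, alpha 4 points, delta −1.3 points. Counted in, 9.96% stands after delta and 19.0% after theta.

    substrate ⇌ target (K = 16.0, k = 0.00150 /s)
    target ⇌ isomer of the product (K = 7.20, k = 0.0510 /s)
    isomer of the product ⇌ substrate (k = 0.00720 /s)
    target → over-reaction product (k = 1.90 × 10⁻⁴ /s)

Target and the isomer of the product relax with a half-life of 0.199 min, short against 50 min. At 0.0138 min, the forward step to that isomer uses target 270 times as fast as the path to over-reaction product. Over-reaction product stands at 6.61% at 50.0 min, and the pool share on the remainder gives 11.3%, beside the flask's 11.3%.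

Read at 20 min, the same flask holds 2.67% over-reaction product, so the pool share gives 11.8%; the computed target is 11.7%.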